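**Plan**
1. Retrosynthesis: the acid and the phenol are unmasked last. The C3=C4 double bond comes from a C4 carbinol by dehydration and the C2 methyl group from a C2–CH2–CHO arm by loss of CO. Both helpers are tied up in a temporary lactol ring.
2. The lactol is cut at C4–C3 and O1–C2 in one stroke into salicylaldehyde 4 and the C20 enal 15 (amine-catalysed vinylogous aldol/oxa-Michael domino reaction).
3. Enabling feature: C2 of the pyran ring is the β-carbon of a 3-methylalk-2-enal unit of the prenyl chain, whose γ-methyl group becomes C3. C4 and O1 sit ortho to each other on the benzene ring (at C4a and C8a) as formyl carbon and phenol oxygen.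
4. Enal 15 is cut at its (Z)-enoate double bond (Still–Gennari) into phosphonate 12 and trisnor aldehyde 9, which comes from (2E,6E)-farnesol by terminal oxidative cleavage.
5. Forward: the benzene ring is bought and formylated, the chain is assembled, the pyran ring and the lactol ring close in the key step, then CO and water are taken out and the protecting groups fall.
6. Stereochemistry: C2 (S) from the chiral amine catalyst in the oxa-Michael event; the two E olefins from farnesol; the Z enoate from the olefination.

Key step: step 10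

Assumption: the facial sense of the oxa-Michael addition is taken from the known domino reaction of salicylaldehydes with β-methyl enals, which calls for the (S)-catalyst to reach 2S; should the sense prove opposite, the equally available (R)-catalyst is used.
Remark: 7, 8 and 12 are racemic; their stereocentres are destroyed in steps 5 and 7. From 20 onward the 2H-chromene is kept from light and heat, because oxa-6π ring opening and reclosure would erase C2.

**Step 1**
Reactants: 1 2,3-dimethylhydroquinone
Product: 2 4-[(tert-butyldimethylsilyl)oxy]-2,3-dimethylphenol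
Conditions: TBSCl (1.0 equiv), imidazole, DMF, 0 °C → rt
Reagents that add atoms: tert-butyldimethylsilyl chloride, CC(C)(C)[Si](C)(C)Cl
Why: Silylation of one of the two equivalent phenols of a symmetric hydroquinone (statistical monoprotection) should give mainly the monoether, separable from the diether and from recovered 1.

**Step 2**
Reactants: 2 4-[(tert-butyldimethylsilyl)oxy]-2,3-dimethylphenol
Product: 4 5-[(tert-butyldimethylsilyl)oxy]-2-hydroxy-3,4-dimethylbenzaldehyde, via salicyl alcohol 3 (not isolated)
Conditions: MgCl2, Et3N, (CH2O)n, THF, reflux; then 1 M HCl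
Reagents that add atoms: paraformaldehyde (as formaldehyde), C=O
Why: Casnati–Skattebøl ortho-formylation, in which the magnesium phenoxide directs formaldehyde to the only free ortho position and the salicyl alcohol 3 is oxidised in the flask by a second formaldehyde through an Oppenauer-type hydride transfer.

**Step 3**
Reactants: 5 (2E,6E)-farnesol
Product: 6 tert-butyldiphenylsilyl ether of (2E,6E)-farnesol
Conditions: TBDPSCl, imidazole, CH2Cl2, rt
Reagents that add atoms: tert-butyldiphenylsilyl chloride, CC(C)(C)[Si](Cl)(c1ccccc1)c1ccccc1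
Why: Standard silylation of a primary allylic alcohol with a group robust enough to pass NBS, periodic acid and KN(SiMe3)2.

**Step 4**
Reactants: 6 tert-butyldiphenylsilyl ether of (2E,6E)-farnesol
Product: 8 racemic 10,11-epoxide of 6, via bromohydrin 7 (not isolated)
Conditions: NBS, THF/H2O, 0 °C; then K2CO3, MeOH, rt
Reagents that add atoms: water, O (epoxide oxygen); N-bromosuccinimide, O=C1CCC(=O)N1Br (bromine of 7, lost again on ring closure)
Why: Bromohydrin formation in aqueous THF should be selective for the terminal trisubstituted olefin (most accessible, the C2 olefin being deactivated by the allylic oxygen), and base then closes the epoxide by an intramolecular Williamson reaction.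

**Step 5**
Reactants: 8 racemic 10,11-epoxide of 6
Product: 9 (4E,8E)-10-[(tert-butyldiphenylsilyl)oxy]-4,8-dimethyldeca-4,8-dienal
Conditions: H5IO6, THF/Et2O, 0 °C
Reagents that add atoms: none
Why: Periodic acid hydrolyses the epoxide to the diol and cleaves it (Malaprade glycol cleavage) to the trisnor aldehyde and acetone without touching the remaining olefins.

**Step 6**
Reactants: 10 methyl 2-[bis(2,2,2-trifluoroethoxy)phosphoryl]acetate; 11 5-bromo-2-methylpent-2-ene
Product: 12 methyl 2-[bis(2,2,2-trifluoroethoxy)phosphoryl]-6-methylhept-5-enoate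
Conditions: NaH, THF/DMF, 0 °C; then 11, NaI (cat.), 50 °C
Reagents that add atoms: none
Why: C-alkylation of the stabilised phosphonoacetate anion with a primary bromide (SN2 with iodide catalysis), an excess of 10 serving to suppress dialkylation.

**Step 7**
Reactants: 9 (4E,8E)-10-[(tert-butyldiphenylsilyl)oxy]-4,8-dimethyldeca-4,8-dienal; 12 methyl 2-[bis(2,2,2-trifluoroethoxy)phosphoryl]-6-methylhept-5-enoate
Product: 13 methyl (2Z,6E,10E)-12-[(tert-butyldiphenylsilyl)oxy]-6,10-dimethyl-2-(4-methylpent-3-en-1-yl)dodeca-2,6,10-trienoate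
Conditions: KN(SiMe3)2, 18-crown-6, THF, −78 °C
Reagents that add atoms: none
Why: Still–Gennari olefination, in which the electron-poor bis(trifluoroethyl) phosphonate eliminates fast from the kinetic adduct so that the ester should end up cis to the chain (2Z), the geometry of the target.

**Step 8**
Reactants: 13 methyl (2Z,6E,10E)-12-[(tert-butyldiphenylsilyl)oxy]-6,10-dimethyl-2-(4-methylpent-3-en-1-yl)dodeca-2,6,10-trienoate
Product: 14 methyl (2Z,6E,10E)-12-hydroxy-6,10-dimethyl-2-(4-methylpent-3-en-1-yl)dodeca-2,6,10-trienoate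
Conditions: Bu4NF, THF, 0 °C → rt
Reagents that add atoms: none
Why: Fluoride cleaves the Si–O bond of the primary silyl ether (desilylation) while the methyl ester and the olefins are inert.

**Step 9**
Reactants: 14 methyl (2Z,6E,10E)-12-hydroxy-6,10-dimethyl-2-(4-methylpent-3-en-1-yl)dodeca-2,6,10-trienoate
Product: 15 methyl (2Z,6E,10E)-6,10-dimethyl-2-(4-methylpent-3-en-1-yl)-12-oxododeca-2,6,10-trienoate
Conditions: MnO2, CH2Cl2, rt
Reagents that add atoms: none
Why: Allylic oxidation with MnO2 converts only the allylic alcohol into the enal and leaves the isolated olefins and the enoate alone.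

**Step 10**
Reactants: 4 5-[(tert-butyldimethylsilyl)oxy]-2-hydroxy-3,4-dimethylbenzaldehyde (1.5 equiv); 15 methyl (2Z,6E,10E)-6,10-dimethyl-2-(4-methylpent-3-en-1-yl)-12-oxododeca-2,6,10-trienoate
Product: 18 bridged lactol (2S,4S in chroman numbering), via dienamine 16 (not isolated), via hydroxy aldehyde 17 (not isolated)
Conditions: (S)-2-{bis[3,5-bis(trifluoromethyl)phenyl][(trimethylsilyl)oxy]methyl}pyrrolidine (30 mol %), PhCO2H (30 mol %), toluene, rt
Reagents that add atoms: none
Why: The amine condenses with 15 to an iminium ion that loses a proton from the C3 methyl group to give the cross-conjugated dienamine 16, whose terminal CH2 adds to the formyl carbon of 4 (vinylogous aldol, future C4–C3 bond of the pyran ring); the conjugated iminium ion so restored takes up the phenol oxygen at its β-carbon (oxa-Michael, future O1–C2 bond), and hydrolysis to 17 and hemiacetal formation end the sequence. The closest known reaction type is the amine-catalysed domino vinylogous aldol/oxa-Michael reaction of salicylaldehydes with 3-methylalk-2-enals to tricyclic lactols, taken here in its diarylprolinol silyl ether-catalysed enantioselective form. The pyran ring closes in 6-exo-trig mode (phenol oxygen onto the iminium β-carbon) and the lactol ring in 6-exo-trig mode (C4 hydroxyl onto the formyl group). C2 is set by the catalyst, in the sense known for this reaction type; C4 follows from C2 because only the 2,4-cis isomer can close the lactol while the aldol and oxa-Michael additions stay reversible, and the lactol carbon is left as an epimer mixture that is lost in step 11. The step needs site selectivity for the methyl group over the neighbouring chain methylene of 15 and for the γ- over the α-carbon of 16, which the unhindered terminal CH2 of 16 and the stable lactol sink should secure, and chemoselectivity for the enal over the enoate, which is α-branched and forms no iminium ion. The geometry of the C2=C3 bond of 15 is lost in 16 and therefore does not matter.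

**Step 11**
Reactants: 18 bridged lactol (2S,4S in chroman numbering)
Product: 19 methyl (2Z,6E)-9-[(2S,4S)-6-[(tert-butyldimethylsilyl)oxy]-4-hydroxy-2,7,8-trimethyl-3,4-dihydro-2H-chromen-2-yl]-6-methyl-2-(4-methylpent-3-en-1-yl)nona-2,6-dienoate
Conditions: RhCl(PPh3)3 (1.1 equiv), toluene, 110 °C, degassed
Reagents that add atoms: none
Why: Tsuji–Wilkinson decarbonylation, in which the lactol opens to aldehyde 17, univalent rhodium inserts into the formyl C–H bond, CO migrates to the metal and C–H reductive elimination leaves the C2 methyl group; the alkyl group on rhodium has no β-hydrogen, and the pyran ring is still saturated so that heat cannot open it.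

**Step 12**
Reactants: 19 methyl (2Z,6E)-9-[(2S,4S)-6-[(tert-butyldimethylsilyl)oxy]-4-hydroxy-2,7,8-trimethyl-3,4-dihydro-2H-chromen-2-yl]-6-methyl-2-(4-methylpent-3-en-1-yl)nona-2,6-dienoate
Product: 20 methyl (2Z,6E)-9-[(2S)-6-[(tert-butyldimethylsilyl)oxy]-2,7,8-trimethyl-2H-chromen-2-yl]-6-methyl-2-(4-methylpent-3-en-1-yl)nona-2,6-dienoate
Conditions: Burgess reagent (MeO2C–N(−)–SO2–N(+)Et3), benzene, 50 °C, dark
Reagents that add atoms: none
Why: Burgess dehydration, in which the sulfamate ester of the benzylic C4 alcohol eliminates thermally in syn fashion with a C3 hydrogen (C2 is quaternary, so only the C3=C4 olefin can form) under neutral conditions that spare the polyene.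

**Step 13**
Reactants: 20 methyl (2Z,6E)-9-[(2S)-6-[(tert-butyldimethylsilyl)oxy]-2,7,8-trimethyl-2H-chromen-2-yl]-6-methyl-2-(4-methylpent-3-en-1-yl)nona-2,6-dienoate
Product: 22 (2Z,6E)-9-[(2S)-6-hydroxy-2,7,8-trimethyl-2H-chromen-2-yl]-6-methyl-2-(4-methylpent-3-en-1-yl)nona-2,6-dienoic acid, via phenol methyl ester 21 (not isolated)
Conditions: LiOH, THF/MeOH/H2O, 45 °C, argon, dark; then 1 M HCl to pH 4, 0 °C
Reagents that add atoms: lithium hydroxide, [Li+].[OH-] (one carboxyl oxygen)
Why: Hydroxide first cleaves the aryl silyl ether by attack at silicon and then saponifies the methyl ester (BAc2), the exclusion of air and light protecting the chromenol from oxidation and C2 from photochemical ring opening.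

**Compound list**
1 | 2,3-dimethylhydroquinone (2,3-dimethylbenzene-1,4-diol) | Cc1c(C)c(O)ccc1O | starting material
2 | 4-[(tert-butyldimethylsilyl)oxy]-2,3-dimethylphenol | Cc1c(C)c(O[Si](C)(C)C(C)(C)C)ccc1O | intermediate
3 | salicyl alcohol, not isolated: 4-[(tert-butyldimethylsilyl)oxy]-6-(hydroxymethyl)-2,3-dimethylphenol | OCc1cc(O[Si](C)(C)C(C)(C)C)c(C)c(C)c1O | intermediate
4 | 5-[(tert-butyldimethylsilyl)oxy]-2-hydroxy-3,4-dimethylbenzaldehyde | O=Cc1cc(O[Si](C)(C)C(C)(C)C)c(C)c(C)c1O | intermediate
5 | (2E,6E)-farnesol, (2E,6E)-3,7,11-trimethyldodeca-2,6,10-trien-1-ol | CC(C)=CCC/C(C)=C/CC/C(C)=C/CO | starting material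
6 | tert-butyl(diphenyl){[(2E,6E)-3,7,11-trimethyldodeca-2,6,10-trien-1-yl]oxy}silane | CC(C)=CCC/C(C)=C/CC/C(C)=C/CO[Si](c1ccccc1)(c1ccccc1)C(C)(C)C | intermediate
7 | bromohydrin, not isolated: (6E,10E)-3-bromo-12-[(tert-butyldiphenylsilyl)oxy]-2,6,10-trimethyldodeca-6,10-dien-2-ol, racemic | CC(C)(O)C(Br)CC/C(C)=C/CC/C(C)=C/CO[Si](c1ccccc1)(c1ccccc1)C(C)(C)C | intermediate
8 | tert-butyl{[(2E,6E)-9-(3,3-dimethyloxiran-2-yl)-3,7-dimethylnona-2,6-dien-1-yl]oxy}diphenylsilane, racemic | CC1(C)OC1CC/C(C)=C/CC/C(C)=C/CO[Si](c1ccccc1)(c1ccccc1)C(C)(C)C | intermediate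
9 | (4E,8E)-10-[(tert-butyldiphenylsilyl)oxy]-4,8-dimethyldeca-4,8-dienal | O=CCC/C(C)=C/CC/C(C)=C/CO[Si](c1ccccc1)(c1ccccc1)C(C)(C)C | intermediate
10 | methyl 2-[bis(2,2,2-trifluoroethoxy)phosphoryl]acetate | COC(=O)CP(=O)(OCC(F)(F)F)OCC(F)(F)F | starting material
11 | 5-bromo-2-methylpent-2-ene | CC(C)=CCCBr | starting material
12 | methyl 2-[bis(2,2,2-trifluoroethoxy)phosphoryl]-6-methylhept-5-enoate, racemic | COC(=O)C(CCC=C(C)C)P(=O)(OCC(F)(F)F)OCC(F)(F)F | intermediate
13 | methyl (2Z,6E,10E)-12-[(tert-butyldiphenylsilyl)oxy]-6,10-dimethyl-2-(4-methylpent-3-en-1-yl)dodeca-2,6,10-trienoate | CC(C)=CCC/C(=C/CC/C(C)=C/CC/C(C)=C/CO[Si](c1ccccc1)(c1ccccc1)C(C)(C)C)C(=O)OC | intermediate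
14 | methyl (2Z,6E,10E)-12-hydroxy-6,10-dimethyl-2-(4-methylpent-3-en-1-yl)dodeca-2,6,10-trienoate | CC(C)=CCC/C(=C/CC/C(C)=C/CC/C(C)=C/CO)C(=O)OC | intermediate
15 | methyl (2Z,6E,10E)-6,10-dimethyl-2-(4-methylpent-3-en-1-yl)-12-oxododeca-2,6,10-trienoate | CC(C)=CCC/C(=C/CC/C(C)=C/CC/C(C)=C/C=O)C(=O)OC | intermediate
16 | dienamine, not isolated: N-[(1E)-3-methylidenebuta-1-enyl] derivative of the (S)-catalyst carrying the rest of the chain of 15 at C3 of the diene | CC(C)=CCC/C(=C/CC/C(C)=C/CCC(=C)/C=C/N1CCC[C@H]1C(O[Si](C)(C)C)(c1cc(cc(c1)C(F)(F)F)C(F)(F)F)c1cc(cc(c1)C(F)(F)F)C(F)(F)F)C(=O)OC | intermediate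
17 | hydroxy aldehyde, not isolated: methyl (2Z,6E)-9-[(2S,4S)-6-[(tert-butyldimethylsilyl)oxy]-4-hydroxy-7,8-dimethyl-2-(2-oxoethyl)-3,4-dihydro-2H-chromen-2-yl]-6-methyl-2-(4-methylpent-3-en-1-yl)nona-2,6-dienoate | CC(C)=CCC/C(=C/CC/C(C)=C/CC[C@@]1(CC=O)C[C@H](O)c2cc(O[Si](C)(C)C(C)(C)C)c(C)c(C)c2O1)C(=O)OC | intermediate
18 | bridged lactol: the (2S,4S)-chroman of 17 in which the C2 arm and the C4 oxygen are joined as C2–CH2–CH(OH)–O–C4 (benzo-fused 2,6-dioxabicyclo[3.3.1]nonan-3-ol; both lactol epimers) | CC(C)=CCC/C(=C/CC/C(C)=C/CC[C@]12C[C@H](OC(O)C1)c1cc(O[Si](C)(C)C(C)(C)C)c(C)c(C)c1O2)C(=O)OC | intermediate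
19 | methyl (2Z,6E)-9-[(2S,4S)-6-[(tert-butyldimethylsilyl)oxy]-4-hydroxy-2,7,8-trimethyl-3,4-dihydro-2H-chromen-2-yl]-6-methyl-2-(4-methylpent-3-en-1-yl)nona-2,6-dienoate | CC(C)=CCC/C(=C/CC/C(C)=C/CC[C@@]1(C)C[C@H](O)c2cc(O[Si](C)(C)C(C)(C)C)c(C)c(C)c2O1)C(=O)OC | intermediate
20 | methyl (2Z,6E)-9-[(2S)-6-[(tert-butyldimethylsilyl)oxy]-2,7,8-trimethyl-2H-chromen-2-yl]-6-methyl-2-(4-methylpent-3-en-1-yl)nona-2,6-dienoate | CC(C)=CCC/C(=C/CC/C(C)=C/CC[C@@]1(C)C=Cc2cc(O[Si](C)(C)C(C)(C)C)c(C)c(C)c2O1)C(=O)OC | intermediate
21 | phenol methyl ester, not isolated: methyl (2Z,6E)-9-[(2S)-6-hydroxy-2,7,8-trimethyl-2H-chromen-2-yl]-6-methyl-2-(4-methylpent-3-en-1-yl)nona-2,6-dienoate | CC(C)=CCC/C(=C/CC/C(C)=C/CC[C@@]1(C)C=Cc2cc(O)c(C)c(C)c2O1)C(=O)OC | intermediate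
22 | (2Z,6E)-9-[(2S)-6-hydroxy-2,7,8-trimethyl-2H-chromen-2-yl]-6-methyl-2-(4-methylpent-3-en-1-yl)nona-2,6-dienoic acid | CC(C)=CCC/C(=C/CC/C(C)=C/CC[C@@]1(C)C=Cc2cc(O)c(C)c(C)c2O1)C(=O)O | target

**Step count**
Total: 13 steps. Longest linear sequence: 10 steps (5 → 22 through steps 3, 4, 5, 7, 8, 9, 10, 11, 12, 13).

**Steps most likely to fail**

Step 10. The dienamine may react through the chain methylene or its α-carbon instead of the methyl terminus, turnover may stall, or the catalyst may discriminate the two faces of the iminium ion too weakly. The fallback sets out from phenol 2 and enal 15 and builds the pyran ring by another bond set (C4–C4a and O1–C2) without catalyst control. The two are heated with PhB(OH)2 and AcOH in toluene at reflux with a water separator. The aryl borate delivers the enal carbonyl carbon to the free ortho position, loss of the boron-bound oxygen gives the ortho-quinone methide, and oxa-6π electrocyclisation should give the racemic silyl chromene ester F1. Preparative HPLC on a chiral stationary phase (amylose tris(3,5-dimethylphenylcarbamate)) then separates 20 from its (R)-antipode F2. The route is rejoined at 20, and steps 10 to 12 are not needed.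

Step 11. The lactol may hold too little open aldehyde for rhodium to insert, or the hot alkylrhodium intermediate may expel the C2 aryloxide and open the pyran ring. The fallback sets out from lactol 18 and inverts the order of the two helper removals, so that rhodium meets a free aldehyde at lower temperature. Pyridinium p-toluenesulfonate (cat.) in toluene at 60 °C should ionise the benzylic C4–O bond and, by loss of a C3 proton, give the chromenyl acetaldehyde F3. Decarbonylation of F3 with RhCl(PPh3)3 in benzene at 50–70 °C in the dark should then give 20 directly, where the route is rejoined; 19 and step 12 are bypassed. The bridged ring that intramolecular hydroacylation of F3 would require argues against that side path.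

Step 7. The α-branch of 12 may erode the Z selectivity or slow the addition of the hindered anion. The fallback sets out from aldehyde 9 and makes the trisubstituted olefin in two stereodefined stages. Phosphonate 10 is brominated (NaOBr, then SnCl2) to the bromophosphonate F4. Its Horner–Wadsworth–Emmons reaction with 9 (KN(SiMe3)2, 18-crown-6, THF, −78 °C) should give the (E)-α-bromo enoate F5, in which the ester is again cis to the chain. Negishi coupling of F5 with (4-methylpent-3-en-1-yl)zinc bromide F6 (from 11, Zn, LiCl, THF) under PdCl2(dppf) catalysis replaces bromine with retention and returns to 13.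

**Further compounds**
F1 | step 10 | racemic methyl (2Z,6E)-9-{6-[(tert-butyldimethylsilyl)oxy]-2,7,8-trimethyl-2H-chromen-2-yl}-6-methyl-2-(4-methylpent-3-en-1-yl)nona-2,6-dienoate | CC(C)=CCC/C(=C/CC/C(C)=C/CCC1(C)C=Cc2cc(O[Si](C)(C)C(C)(C)C)c(C)c(C)c2O1)C(=O)OC
F2 | step 10 | (R)-antipode of 20 | CC(C)=CCC/C(=C/CC/C(C)=C/CC[C@]1(C)C=Cc2cc(O[Si](C)(C)C(C)(C)C)c(C)c(C)c2O1)C(=O)OC
F3 | step 11 | methyl (2Z,6E)-9-[(2R)-6-[(tert-butyldimethylsilyl)oxy]-7,8-dimethyl-2-(2-oxoethyl)-2H-chromen-2-yl]-6-methyl-2-(4-methylpent-3-en-1-yl)nona-2,6-dienoate | CC(C)=CCC/C(=C/CC/C(C)=C/CC[C@@]1(CC=O)C=Cc2cc(O[Si](C)(C)C(C)(C)C)c(C)c(C)c2O1)C(=O)OC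
F4 | step 7 | methyl 2-[bis(2,2,2-trifluoroethoxy)phosphoryl]-2-bromoacetate | COC(=O)C(Br)P(=O)(OCC(F)(F)F)OCC(F)(F)F
F5 | step 7 | methyl (2E,6E,10E)-2-bromo-12-[(tert-butyldiphenylsilyl)oxy]-6,10-dimethyldodeca-2,6,10-trienoate | COC(=O)/C(Br)=C\CC/C(C)=C/CC/C(C)=C/CO[Si](c1ccccc1)(c1ccccc1)C(C)(C)C
F6 | step 7 | (4-methylpent-3-en-1-yl)zinc bromide | CC(C)=CCC[Zn]Br
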